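## Analysis of the target

- Target 35 is built around an oxygen-bridged cage, a 4-oxatricyclo[4.3.1.0^3,7]dec-8-ene. In cage numbering C-1 is the bridgehead carbinol, C-2 the ketone, C-3 the prenylated ether carbon, O-4/C-5 the gem-dimethyl ether bridge, C-6 the ring-fusion CH, C-7 the oxygenated bridgehead, C-8=C-9 the enoate alkene and C-10 the CH2. The cage is joined through a spiro 1,3-dioxan-4-one to ring A, a cyclohex-2-ene-1,4-dione fused to a 2,2-dimethyl-2H-pyran.
- There are six stereocentres. C-1, C-3, C-6 and C-7 are tied to one another by the ring connections, so the cage can exist as one diastereomer only and just its absolute sense must be set. The spiro ketal carbon and the neighbouring CH(prenyl) of ring A are the only centres that can vary, and both sit where they can equilibrate (ketal carbon, α-keto methine).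
- Sensitive groups are the bridgehead α-ketol (C-1 OH next to the C-2 ketone) and the C-2 ketone itself, which is non-enolisable, lies between two fully substituted carbons and is a vinylogous β-keto ester that base can cleave at C-1/C-2. The acyloxy ketal of the spiro centre, the enedione, the two prenyl groups and the 2H-chromene (acid, electrophilic oxidants) are also sensitive.
- The difficulty lies in four contiguous fully substituted carbons (C-1, C-2, C-3, C-7), the quaternary C-3 with its prenyl group on the face away from the carbocycle, and two tertiary alcohols, one of which ends in the ketal.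
- The strategy rests on one feature: C-1 is γ to the lactone carbonyl through C-9=C-8 and is bonded to C-2, which is at the acyl oxidation level once C-1/C-2 is cut. The C-1–C-2 bond is therefore the retron of a vinylogous Claisen (Dieckmann) condensation between an enoate dienolate and a carboxylic acid derivative on C-3.

## Retrosynthetic reasoning

**35 ⇒ 26 + 33.** The lactone C–O bond and the ether C–O bond at the spiro carbon are cut. Both end at a carbon that is the hydroxyl-bearing carbon of hydroxyquinone 33, so the spiro ring is formally the ketal of a β-hydroxy acid with a carbonyl group. The cut divides the molecule into halves of similar size and removes the two equilibrating centres. Forward, 26 must acylate the hydroxyl of 33 (giving 34), the C-7 hydroxyl must add to the acyloxy-bearing carbon, and the enolate must be protonated at carbon.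

**26 ⇒ 25 ⇒ 24.** These are functional-group changes only: acid from methyl ester, free alcohols from silyl ethers. The silyl groups are needed because the C-7 oxygen must not be an alkoxide, and the C-1 oxygen not a free hydroxyl, while strong base is present. The ester has to be hydrolysed without hydroxide, because the C-2 ketone is open to retro-Claisen cleavage.

**24 ⇒ 21 (key disconnection).** The C-1–C-2 bond is cut. It joins two fully substituted carbons and closes the bicyclo[2.2.2]octene, and its polarity is natural: a γ-nucleophile from the enoate and an acyl electrophile on C-3. The precursor 21 is a cis-fused oxolane–cyclohexene with a single acidic hydrogen. Forward, base must generate dienolate 22, the γ-carbon must reach the amide carbonyl, and the adduct 23 must hold until work-up.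

**21 ⇒ 19 ⇒ 18.** The N-methoxy-N-methylamide is traced back to a tert-butyl ester. The tert-butyl ester is what the asymmetric alkylation at the start needs, so the change of acyl group is placed after the bicycle is complete.

**18 ⇒ 16 ⇒ 14.** The bond between the enoate α-carbon and the tertiary carbinol is cut.
- Adding a metallated acrylate to the ketone of 12 and closing the ring by metathesis was considered and dropped. An external nucleophile approaches the oxolanone carbonyl anti to the adjacent C-4 side chain, which places the new carbon on the face opposite to that chain and to the ester; the cage needs all three on one face.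
- Making the bond from the side chain itself forces a cis ring fusion. The retron is therefore a thiolate-triggered Michael–aldol closure (via 15), followed by removal of sulfur through 17.

**14 ⇒ 12 + 13, and 12 ⇒ 7 + 11.** The enoate comes from cross-metathesis of the vinyl group with 13. The C-4/CH2 bond is cut as an enolate alkylation. An epoxide-based four-carbon electrophile was considered and set aside because its site of attack by enolates is unreliable; triflate 11 can only react at its CH2. The configuration at C-4 is the one centre not strongly controlled; it is epimerisable and is handled by separation and recycling.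

**7 ⇒ 5 + 6, and 5 ⇒ 4 ⇒ 3 ⇒ 1 + 2.** The quaternary centre is cut at its prenyl bond: catalytic asymmetric alkylation of the β-keto ester with 6 is the only source of absolute configuration. The oxolanone is opened at its ring C–O bond (carbenoid O–H insertion). An ether-diester Dieckmann closure was set aside because the ester enolate β to the ether oxygen would eliminate it.

**11 ⇐ 10 ⇐ 9 ⇐ 8.** The electrophile comes from a four-carbon chiral diol. Its stereocentre is kept only to keep intermediates single; the key step erases it.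

**33 ⇐ 32 ⇐ 30 ⇐ 29 ⇐ 28 ⇐ 27 + 6 (and 31).** The pyran ring is cut back to a hydroxyquinone C–H and aldehyde 31, and the quinone to a tetra-oxygenated arene. The prenyl group is placed by directed metalation between two methoxy groups, where regiochemistry is unambiguous.

## Alternatives that were turned down

**Alternative 1:**
- Disconnection: the C-6–C-7 bond and the C-5–O-4 ether bond are cut together. This unravels oxolane and bicyclooctene to a monocyclic cyclohex-2-ene-1,4-dione A1 with a prenyl carbinol (future C-1) and an allyl carbinol (future C-3).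
- Forward key step: a Lewis acid activates the ketone next to the enoate, the prenyl alkene attacks it (Prins), and the hydroxyl on the future C-3 captures the tertiary cation, giving A2.
- For it: two rings, two bonds and the C-6/C-7 relationship arise in one step from a flat precursor that dearomatisation of a benzoate could supply. On step economy and complexity gained per step it is stronger than the chosen route.
- Against it:
  - A1 carries two tertiary α-ketols on a doubly activated enedione and is open to ketol shifts, retro-aldol cleavage and rearomatisation.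
  - Its two carbinol centres must be set trans and in one enantiomeric series on a ring without a handle.
  - The cation can instead be trapped by the nearer hydroxyl (plain cycloetherification, no C–C bond), lose a proton, or the other ketone can react.
  - The allyl group must still be converted into prenyl.
- Comparison: the chosen strategy gives up that brevity for stereocentres set one at a time by defined elements and a key step with only one possible regiochemical outcome.

**Alternative 2:**
- Disconnection: the C-7–C-8 and C-6–C-10 bonds are cut, taking the carbocycle off the oxolane and leading to silyl enol ether A3 (derived from 7) and pyrone A4.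
- Forward key step: an inverse-demand cycloaddition bonds the nucleophilic enol ether carbon to C-6 of the pyrone and the silyloxy carbon to the ester-bearing C-3; loss of CO2 gives cyclohexadiene A5.
- For it: it uses the same enantioenriched oxolanone 7, forms both ring bonds at once so the cis fusion is automatic, and delivers the carbocycle with its ester and with oxygen at the future C-1. Up to the bicycle it is shorter and more convergent than steps 8–11 of the chosen route.
- Against it:
  - The two faces of the enol ether differ only by prenyl versus ester on the neighbouring quaternary carbon, and the cage needs attack on the ester face.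
  - A tetrasubstituted enol ether between a quaternary and a gem-dimethyl carbon is a poor dienophile, and the temperatures needed invite loss of silanol from A5 to a benzoate.
  - In A5 the future C-1 is an sp2 enol ester carbon. The cage bond would then need a reductive ketone–ester coupling or another umpolung, which is harder than an acylation with natural polarity.
- Comparison: the chosen strategy keeps C-1 as a carbinol methine whose deprotonation gives exactly the required nucleophile.

**Alternative 3:**
- Disconnection: the C-7–C-8 bond of the free cage ester A7 is cut, leading to A6, an oxolane-fused cyclohexane-1,3-dione with a tertiary propargylic alcohol bearing an ynoate.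
- Forward key step: a copper hydride reduces the ynoate in conjugate fashion and the allenolate adds through its α-carbon to the ketone at the future C-7 (reductive aldol).
- For it: aldol addition to a ketone is easier than acylation by a hindered amide; attack on the other ketone would need a four-membered ring, so regiochemistry is again set by the tether; and A7 is identical with 25, so protecting-group steps are saved. On the key step itself this alternative is at least as strong.
- Against it:
  - A6 already contains the C-1–C-2 bond between two fully substituted carbons, so the hardest bond of the cage is only moved into the synthesis of the precursor.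
  - That precursor is a non-enolisable 1,3-diketone with three stereocentres and a tertiary α-ketol, liable to retro-Claisen cleavage under the nucleophilic reducing conditions.
- Comparison: the chosen strategy offers a precursor made from a simple oxolanone by steps that each form one bond at an activated centre, and concentrates the risk in one step.

Key step: step 14

Assumption: which antipode of the phase-transfer catalyst gives the (2R) product 7 must be found by trying both commercial antipodes; the route assumes the right one is used.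

Remark: the (R) configuration of diol 8 is a convenience, since that centre is planarised in step 14.

## Route

Step 1
Reactants: 1 tert-butyl acetoacetate; 2 acetone
Product: 3 tert-butyl 5-hydroxy-5-methyl-3-oxohexanoate
Conditions: LiN(iPr)2 (2.2 equiv), THF, −78 → 0 °C; 2, −78 °C; AcOH, −78 °C
Reagents that add atoms: none
Why: The 1,3-dianion of the β-keto ester adds through its terminal carbon to the ketone (γ-selective dianion aldol addition); the cold acidic quench prevents retro-aldol loss of acetone.

Step 2
Reactants: 3 tert-butyl 5-hydroxy-5-methyl-3-oxohexanoate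
Product: 4 tert-butyl 2-diazo-5-hydroxy-5-methyl-3-oxohexanoate
Conditions: 4-acetamidobenzenesulfonyl azide, Et3N, MeCN, 0 °C → rt
Reagents that add atoms: 4-acetamidobenzenesulfonyl azide, CC(=O)Nc1ccc(cc1)S(=O)(=O)N=[N+]=[N-]
Why: Regitz diazo transfer to the doubly activated methylene; the tertiary alcohol does not react.

Step 3
Reactants: 4 tert-butyl 2-diazo-5-hydroxy-5-methyl-3-oxohexanoate
Product: 5 tert-butyl 5,5-dimethyl-3-oxooxolane-2-carboxylate (racemic)
Conditions: Rh2(OAc)4 (1 mol%), CH2Cl2, 40 °C
Reagents that add atoms: none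
Why: The rhodium carbenoid inserts into the tertiary O–H bond to close the five-membered ether (intramolecular O–H insertion), a standard entry to 3-oxooxolane-2-carboxylates; the C-2 centre is enolised in the next step.

Step 4
Reactants: 5 tert-butyl 5,5-dimethyl-3-oxooxolane-2-carboxylate; 6 prenyl bromide
Product: 7 tert-butyl (2R)-5,5-dimethyl-2-(3-methylbut-2-en-1-yl)-3-oxooxolane-2-carboxylate
Conditions: N-spiro bis(binaphthyl)ammonium bromide with 3,3'-bis(3,4,5-trifluorophenyl) groups (1 mol%), K2CO3 (solid), toluene, 0 °C
Reagents that add atoms: none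
Why: Asymmetric phase-transfer C-alkylation of a cyclic β-keto tert-butyl ester; the chiral ammonium enolate ion pair exposes one face to the allylic bromide. This sets the quaternary C-2 as R, the only source of absolute configuration in the cage.

Step 5
Reactants: 8 (2R)-but-3-ene-1,2-diol
Product: 9 (2R)-1,2-bis[(tert-butyldimethylsilyl)oxy]but-3-ene
Conditions: TBSCl (2.3 equiv), imidazole, DMF, rt
Reagents that add atoms: tert-butyldimethylsilyl chloride, CC(C)(C)[Si](C)(C)Cl
Why: Routine silylation of both hydroxyl groups.

Step 6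
Reactants: 9 (2R)-1,2-bis[(tert-butyldimethylsilyl)oxy]but-3-ene
Product: 10 (2R)-2-[(tert-butyldimethylsilyl)oxy]but-3-en-1-ol
Conditions: HF·pyridine, pyridine/THF, 0 °C
Reagents that add atoms: none
Why: The primary silyl ether is cleaved much faster than the secondary allylic one.

Step 7
Reactants: 10 (2R)-2-[(tert-butyldimethylsilyl)oxy]but-3-en-1-ol
Product: 11 (2R)-2-[(tert-butyldimethylsilyl)oxy]but-3-en-1-yl trifluoromethanesulfonate
Conditions: Tf2O, 2,6-lutidine, CH2Cl2, −78 °C; used at once
Reagents that add atoms: trifluoromethanesulfonic anhydride, O=S(=O)(OS(=O)(=O)C(F)(F)F)C(F)(F)F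
Why: Sulfonylation of the primary alcohol at low temperature with a hindered base gives an electrophile that can only be attacked at its CH2.

Step 8
Reactants: 7 tert-butyl (2R)-5,5-dimethyl-2-(3-methylbut-2-en-1-yl)-3-oxooxolane-2-carboxylate; 11 (2R)-2-[(tert-butyldimethylsilyl)oxy]but-3-en-1-yl trifluoromethanesulfonate
Product: 12 tert-butyl (2R,4S)-4-{(2S)-2-[(tert-butyldimethylsilyl)oxy]but-3-en-1-yl}-5,5-dimethyl-2-(3-methylbut-2-en-1-yl)-3-oxooxolane-2-carboxylate (side chain cis to the ester)
Conditions: LiN(SiMe3)2 (1.05 equiv), THF, −78 °C; 11, −78 → −30 °C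
Reagents that add atoms: none
Why: Only C-4 can be enolised, and a primary triflate is reactive enough for SN2 C-alkylation next to the gem-dimethyl carbon (ketone enolate alkylation). The two C-2 substituents differentiate the enolate faces only weakly, so the (4S) epimer is isolated by chromatography and the C-4 epimer is returned to the mixture by DBU equilibration of the α-keto methine.

Step 9
Reactants: 12 tert-butyl (2R,4S)-4-{(2S)-2-[(tert-butyldimethylsilyl)oxy]but-3-en-1-yl}-5,5-dimethyl-2-(3-methylbut-2-en-1-yl)-3-oxooxolane-2-carboxylate; 13 methyl acrylate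
Product: 14 tert-butyl (2R,4S)-4-{(2S,3E)-2-[(tert-butyldimethylsilyl)oxy]-5-methoxy-5-oxopent-3-en-1-yl}-5,5-dimethyl-2-(3-methylbut-2-en-1-yl)-3-oxooxolane-2-carboxylate
Conditions: second-generation Hoveyda–Grubbs catalyst (5 mol%), 13 (5 equiv), CH2Cl2, 40 °C
Reagents that add atoms: none
Why: Olefin cross-metathesis of the monosubstituted vinyl group with an acrylate gives the E-enoate; the trisubstituted prenyl alkene is far less reactive and ring closure onto it is geometrically impossible.

Step 10
Reactants: 14 tert-butyl (2R,4S)-4-{(2S,3E)-2-[(tert-butyldimethylsilyl)oxy]-5-methoxy-5-oxopent-3-en-1-yl}-5,5-dimethyl-2-(3-methylbut-2-en-1-yl)-3-oxooxolane-2-carboxylate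
Product: 16 1-tert-butyl 7-methyl (1R)-5-[(tert-butyldimethylsilyl)oxy]-3,3-dimethyl-1-(3-methylbut-2-en-1-yl)-6-(phenylsulfanyl)-7a-[(triethylsilyl)oxy]octahydro-2-benzofuran-1,7-dicarboxylate (cis-fused; C-1 ester on the face of the carbocycle; epimers at C-6/C-7), via tertiary aldol alcohol 15 (not isolated)
Conditions: PhSLi (from PhSH and n-BuLi, 1.2 equiv), THF, −78 → −20 °C; then TESOTf, 2,6-lutidine, −78 → 0 °C
Reagents that add atoms: thiophenol, Sc1ccccc1; triethylsilyl trifluoromethanesulfonate, CC[Si](CC)(CC)OS(=O)(=O)C(F)(F)F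
Why: Thiolate conjugate addition generates the ester enolate without a strong base, and this closes onto the ring ketone from the side chain (tandem thia-Michael/intramolecular aldol, a stepwise Morita–Baylis–Hillman equivalent). Because the chain sits cis to the C-1 ester, the six-membered ring can only form cis-fused on that face, which sets the carbinol centre (oxygen on the prenyl face). Silylating the alkoxide in the same flask blocks retro-aldol; the two centres at C-6/C-7 are removed in step 11.

Step 11
Reactants: 16 1-tert-butyl 7-methyl (1R)-5-[(tert-butyldimethylsilyl)oxy]-3,3-dimethyl-1-(3-methylbut-2-en-1-yl)-6-(phenylsulfanyl)-7a-[(triethylsilyl)oxy]octahydro-2-benzofuran-1,7-dicarboxylate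
Product: 18 1-tert-butyl 7-methyl (1R,3aS,5S,7aS)-5-[(tert-butyldimethylsilyl)oxy]-3,3-dimethyl-1-(3-methylbut-2-en-1-yl)-7a-[(triethylsilyl)oxy]-1,3,3a,4,5,7a-hexahydro-2-benzofuran-1,7-dicarboxylate, via sulfoxide 17 (not isolated)
Conditions: mCPBA (1.0 equiv), CH2Cl2, −78 °C; then DBU, 0 °C → rt
Reagents that add atoms: none
Why: Sulfide oxidation is much faster than epoxidation of the prenyl group at −78 °C, and base-induced β-elimination of benzenesulfenate through the ester enolate gives the conjugated enoate whatever the relative configuration at C-6/C-7 (sulfoxide elimination).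

Step 12
Reactants: 18 1-tert-butyl 7-methyl (1R,3aS,5S,7aS)-5-[(tert-butyldimethylsilyl)oxy]-3,3-dimethyl-1-(3-methylbut-2-en-1-yl)-7a-[(triethylsilyl)oxy]-1,3,3a,4,5,7a-hexahydro-2-benzofuran-1,7-dicarboxylate
Product: 19 (1R,3aS,5S,7aS)-5-[(tert-butyldimethylsilyl)oxy]-7-(methoxycarbonyl)-3,3-dimethyl-1-(3-methylbut-2-en-1-yl)-7a-[(triethylsilyl)oxy]-1,3,3a,4,5,7a-hexahydro-2-benzofuran-1-carboxylic acid
Conditions: TMSOTf (3 equiv), 2,6-lutidine (4 equiv), CH2Cl2, 0 °C; pH 5 buffer
Reagents that add atoms: none
Why: Silyl triflate with a hindered base converts the tert-butyl ester into a silyl ester with loss of isobutene, which hydrolyses on work-up; silyl ethers and the methyl ester are untouched (Lewis-acid tert-butyl ester cleavage).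

Step 13
Reactants: 19 (1R,3aS,5S,7aS)-5-[(tert-butyldimethylsilyl)oxy]-7-(methoxycarbonyl)-3,3-dimethyl-1-(3-methylbut-2-en-1-yl)-7a-[(triethylsilyl)oxy]-1,3,3a,4,5,7a-hexahydro-2-benzofuran-1-carboxylic acid
Product: 21 methyl (1R,3aS,5S,7aS)-5-[(tert-butyldimethylsilyl)oxy]-1-[methoxy(methyl)carbamoyl]-3,3-dimethyl-1-(3-methylbut-2-en-1-yl)-7a-[(triethylsilyl)oxy]-1,3,3a,4,5,7a-hexahydro-2-benzofuran-7-carboxylate, via acid chloride 20 (not isolated)
Conditions: 1-chloro-N,N,2-trimethylprop-1-en-1-amine, CH2Cl2, 0 °C; then MeNHOMe·HCl, pyridine, 0 °C → rt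
Reagents that add atoms: N,O-dimethylhydroxylamine hydrochloride, CNOC.Cl
Why: The chloroenamine makes the hindered acid chloride under neutral conditions that spare the silyl ethers, and the small acyl chloride then acylates the hydroxylamine (amide formation through an acid chloride).

Step 14
Reactants: 21 methyl (1R,3aS,5S,7aS)-5-[(tert-butyldimethylsilyl)oxy]-1-[methoxy(methyl)carbamoyl]-3,3-dimethyl-1-(3-methylbut-2-en-1-yl)-7a-[(triethylsilyl)oxy]-1,3,3a,4,5,7a-hexahydro-2-benzofuran-7-carboxylate
Product: 24 methyl (3R)-1-[(tert-butyldimethylsilyl)oxy]-5,5-dimethyl-3-(3-methylbut-2-en-1-yl)-2-oxo-7-[(triethylsilyl)oxy]-4-oxatricyclo[4.3.1.0^3,7]dec-8-ene-8-carboxylate, via potassium dienolate 22 (not isolated), via tetrahedral adduct 23 (not isolated)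
Conditions: KN(SiMe3)2 (1.3 equiv), THF, −78 → −40 °C; AcOH, −78 °C
Reagents that add atoms: none
Why: KN(SiMe3)2 removes the C-5 hydrogen (allylic, γ to the ester, α to the silyloxy group), the only acidic hydrogen, giving dienolate 22 and planarising C-5, so the configuration there in 21 does not matter. The γ-carbon attacks the N-methoxy-N-methylamide carbonyl held on the cis-fused oxolane; this is an intramolecular vinylogous Claisen (Dieckmann) condensation, the closest known types being γ-acylation of extended ester dienolates and ketone synthesis from N-methoxy-N-methylamides. The new ring (C-5, the amide carbon, C-1, C-7a, C-7, C-6) closes 6-exo-trig through a boat and completes the bicyclo[2.2.2]octene. α-Attack would give a four-membered ring, so γ-regioselectivity needs no reagent control. The new bridgehead centre can only form on the face that carries the amide, so it is dictated by the C-1 and C-7a centres set in steps 4 and 10. The potassium-chelated adduct 23 survives until the acidic quench, so no alkoxide is released that could reopen the non-enolisable ketone by retro-Claisen cleavage. The step needs closure to outrun β-loss of the 7a-silyloxy group from the dienolate; in the conformer required for closure the amide-bearing carbon is pseudoaxial and the bulky silyloxy group pseudoequatorial, nearly orthogonal to the π-system, which disfavours that elimination.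

Step 15
Reactants: 24 methyl (3R)-1-[(tert-butyldimethylsilyl)oxy]-5,5-dimethyl-3-(3-methylbut-2-en-1-yl)-2-oxo-7-[(triethylsilyl)oxy]-4-oxatricyclo[4.3.1.0^3,7]dec-8-ene-8-carboxylate
Product: 25 methyl (3R)-1,7-dihydroxy-5,5-dimethyl-3-(3-methylbut-2-en-1-yl)-2-oxo-4-oxatricyclo[4.3.1.0^3,7]dec-8-ene-8-carboxylate
Conditions: HF·pyridine, THF, 0 °C → rt
Reagents that add atoms: none
Why: Acidic fluoride removes both silyl ethers without exposing the α-ketol and the cleavable ketone to base (fluoride desilylation).

Step 16
Reactants: 25 methyl (3R)-1,7-dihydroxy-5,5-dimethyl-3-(3-methylbut-2-en-1-yl)-2-oxo-4-oxatricyclo[4.3.1.0^3,7]dec-8-ene-8-carboxylate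
Product: 26 (3R)-1,7-dihydroxy-5,5-dimethyl-3-(3-methylbut-2-en-1-yl)-2-oxo-4-oxatricyclo[4.3.1.0^3,7]dec-8-ene-8-carboxylic acid
Conditions: Me3SnOH (5 equiv), ClCH2CH2Cl, 70 °C; then 0.1 M HCl
Reagents that add atoms: trimethyltin hydroxide, C[Sn](C)(C)O
Why: Trimethyltin hydroxide cleaves hindered methyl esters under nearly neutral conditions, which avoids hydroxide-induced retro-Claisen opening of the cage ketone.

Step 17
Reactants: 27 1,2,3,5-tetramethoxybenzene; 6 prenyl bromide
Product: 28 1,2,3,5-tetramethoxy-4-(3-methylbut-2-en-1-yl)benzene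
Conditions: n-BuLi, THF, 0 °C; CuBr·SMe2 (10 mol%), 6, −78 → 0 °C
Reagents that add atoms: none
Why: Directed ortho-metalation occurs at the position flanked by two methoxy groups, and copper-mediated allylation gives the linear prenyl arene.

Step 18
Reactants: 28 1,2,3,5-tetramethoxy-4-(3-methylbut-2-en-1-yl)benzene
Product: 29 2,6-dimethoxy-3-(3-methylbut-2-en-1-yl)cyclohexa-2,5-diene-1,4-dione
Conditions: (NH4)2Ce(NO3)6 (2.2 equiv), MeCN/H2O, 0 °C
Reagents that add atoms: water, O
Why: Oxidative demethylation of the para-dimethoxy pair gives the 1,4-quinone; short exposure at 0 °C spares the prenyl group.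

Step 19
Reactants: 29 2,6-dimethoxy-3-(3-methylbut-2-en-1-yl)cyclohexa-2,5-diene-1,4-dione
Product: 30 2-hydroxy-6-methoxy-5-(3-methylbut-2-en-1-yl)cyclohexa-2,5-diene-1,4-dione
Conditions: NaOH (1 M aq., 2.2 equiv), MeOH, 0 °C; then HCl
Reagents that add atoms: sodium hydroxide, [Na+].[OH-]
Why: Hydroxide adds to the methoxy-bearing carbon of the less substituted enone arm and expels methoxide (vinylogous ester hydrolysis by addition–elimination); the resulting vinylogous carboxylate resists a second attack.

Step 20
Reactants: 30 2-hydroxy-6-methoxy-5-(3-methylbut-2-en-1-yl)cyclohexa-2,5-diene-1,4-dione; 31 3-methylbut-2-enal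
Product: 32 7-methoxy-2,2-dimethyl-6-(3-methylbut-2-en-1-yl)-2H-chromene-5,8-dione
Conditions: ethylenediammonium diacetate (10 mol%), toluene, 80 °C
Reagents that add atoms: none
Why: Knoevenagel condensation at the nucleophilic C–H next to the hydroxyl, then oxa-6π electrocyclisation through the enol oxygen, gives the 2H-pyran with the para-quinone kept.

Step 21
Reactants: 32 7-methoxy-2,2-dimethyl-6-(3-methylbut-2-en-1-yl)-2H-chromene-5,8-dione
Product: 33 7-hydroxy-2,2-dimethyl-6-(3-methylbut-2-en-1-yl)-2H-chromene-5,8-dione
Conditions: NaOH (1 M aq.), MeOH/THF, rt; then HCl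
Reagents that add atoms: sodium hydroxide, [Na+].[OH-]
Why: The remaining methoxy group is a vinylogous methyl ester and is hydrolysed by addition–elimination; loss of methoxide is irreversible, whereas opening at the pyran oxygen would simply re-close.

Step 22
Reactants: 26 (3R)-1,7-dihydroxy-5,5-dimethyl-3-(3-methylbut-2-en-1-yl)-2-oxo-4-oxatricyclo[4.3.1.0^3,7]dec-8-ene-8-carboxylic acid; 33 7-hydroxy-2,2-dimethyl-6-(3-methylbut-2-en-1-yl)-2H-chromene-5,8-dione
Product: 35 CNP0222516.1 (target; spiro 1,3-dioxan-4-one, configuration as in the SMILES), via acyloxyquinone 34 (not isolated)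
Conditions: 2,4,6-trichlorobenzoyl chloride, Et3N, THF, 0 °C; 33, DMAP (cat.), toluene, rt; then camphorsulfonic acid (10 mol%), CH2Cl2, rt
Reagents that add atoms: none
Why: Proposed new method: mixed-anhydride O-acylation of the vinylogous acid 33 gives 34, whose acyloxy-bearing carbon is the β-carbon of an enone; the tertiary C-7 hydroxyl adds there 6-exo-trig (oxa-Michael) and C-protonation of the enolate gives the spiro ketal, the closest known types being conjugate addition of alcohols to 2-oxy-1,4-quinones and acid-catalysed 1,3-dioxan-4-one formation from β-hydroxy acids and ketones. Both new centres form reversibly, so the acid equilibration is expected to settle on the isomer with the ring A carbonyl carbon of the spiro centre on the side of the cage methine C-6 and the prenyl group trans to the cage ether oxygen, as in the target.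

## Compound list

1 | tert-butyl acetoacetate | CC(=O)CC(=O)OC(C)(C)C | starting material
2 | acetone | CC(C)=O | starting material
3 | tert-butyl 5-hydroxy-5-methyl-3-oxohexanoate | CC(C)(O)CC(=O)CC(=O)OC(C)(C)C | intermediate
4 | tert-butyl 2-diazo-5-hydroxy-5-methyl-3-oxohexanoate | CC(C)(O)CC(=O)C(=[N+]=[N-])C(=O)OC(C)(C)C | intermediate
5 | tert-butyl 5,5-dimethyl-3-oxooxolane-2-carboxylate (racemic) | CC1(C)CC(=O)C(O1)C(=O)OC(C)(C)C | intermediate
6 | prenyl bromide | CC(C)=CCBr | starting material
7 | tert-butyl (2R)-5,5-dimethyl-2-(3-methylbut-2-en-1-yl)-3-oxooxolane-2-carboxylate | CC1(C)O[C@@](CC=C(C)C)(C(=O)OC(C)(C)C)C(=O)C1 | intermediate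
8 | (2R)-but-3-ene-1,2-diol | C=C[C@@H](O)CO | starting material
9 | (2R)-1,2-bis[(tert-butyldimethylsilyl)oxy]but-3-ene | C=C[C@@H](O[Si](C)(C)C(C)(C)C)CO[Si](C)(C)C(C)(C)C | intermediate
10 | (2R)-2-[(tert-butyldimethylsilyl)oxy]but-3-en-1-ol | C=C[C@@H](O[Si](C)(C)C(C)(C)C)CO | intermediate
11 | (2R)-2-[(tert-butyldimethylsilyl)oxy]but-3-en-1-yl trifluoromethanesulfonate | C=C[C@@H](O[Si](C)(C)C(C)(C)C)COS(=O)(=O)C(F)(F)F | intermediate
12 | tert-butyl (2R,4S)-4-{(2S)-2-[(tert-butyldimethylsilyl)oxy]but-3-en-1-yl}-5,5-dimethyl-2-(3-methylbut-2-en-1-yl)-3-oxooxolane-2-carboxylate | C=C[C@@H](O[Si](C)(C)C(C)(C)C)C[C@H]1C(C)(C)O[C@@](CC=C(C)C)(C(=O)OC(C)(C)C)C1=O | intermediate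
13 | methyl acrylate | C=CC(=O)OC | starting material
14 | tert-butyl (2R,4S)-4-{(2S,3E)-2-[(tert-butyldimethylsilyl)oxy]-5-methoxy-5-oxopent-3-en-1-yl}-5,5-dimethyl-2-(3-methylbut-2-en-1-yl)-3-oxooxolane-2-carboxylate | COC(=O)/C=C/[C@@H](O[Si](C)(C)C(C)(C)C)C[C@H]1C(C)(C)O[C@@](CC=C(C)C)(C(=O)OC(C)(C)C)C1=O | intermediate
15 | tertiary aldol alcohol: 1-tert-butyl 7-methyl (1R)-5-[(tert-butyldimethylsilyl)oxy]-7a-hydroxy-3,3-dimethyl-1-(3-methylbut-2-en-1-yl)-6-(phenylsulfanyl)octahydro-2-benzofuran-1,7-dicarboxylate (cis-fused, epimers at C-6/C-7) | COC(=O)C1C(Sc3ccccc3)[C@@H](O[Si](C)(C)C(C)(C)C)C[C@H]2C(C)(C)O[C@@](CC=C(C)C)(C(=O)OC(C)(C)C)[C@@]12O | intermediate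
16 | 7a-triethylsilyl ether of 15 | COC(=O)C1C(Sc3ccccc3)[C@@H](O[Si](C)(C)C(C)(C)C)C[C@H]2C(C)(C)O[C@@](CC=C(C)C)(C(=O)OC(C)(C)C)[C@@]12O[Si](CC)(CC)CC | intermediate
17 | sulfoxide of 16 (6-phenylsulfinyl) | COC(=O)C1C(S(=O)c3ccccc3)[C@@H](O[Si](C)(C)C(C)(C)C)C[C@H]2C(C)(C)O[C@@](CC=C(C)C)(C(=O)OC(C)(C)C)[C@@]12O[Si](CC)(CC)CC | intermediate
18 | 1-tert-butyl 7-methyl (1R,3aS,5S,7aS)-5-[(tert-butyldimethylsilyl)oxy]-3,3-dimethyl-1-(3-methylbut-2-en-1-yl)-7a-[(triethylsilyl)oxy]-1,3,3a,4,5,7a-hexahydro-2-benzofuran-1,7-dicarboxylate | COC(=O)C1=C[C@@H](O[Si](C)(C)C(C)(C)C)C[C@H]2C(C)(C)O[C@@](CC=C(C)C)(C(=O)OC(C)(C)C)[C@@]12O[Si](CC)(CC)CC | intermediate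
19 | (1R,3aS,5S,7aS)-5-[(tert-butyldimethylsilyl)oxy]-7-(methoxycarbonyl)-3,3-dimethyl-1-(3-methylbut-2-en-1-yl)-7a-[(triethylsilyl)oxy]-1,3,3a,4,5,7a-hexahydro-2-benzofuran-1-carboxylic acid | COC(=O)C1=C[C@@H](O[Si](C)(C)C(C)(C)C)C[C@H]2C(C)(C)O[C@@](CC=C(C)C)(C(O)=O)[C@@]12O[Si](CC)(CC)CC | intermediate
20 | acid chloride of 19 | COC(=O)C1=C[C@@H](O[Si](C)(C)C(C)(C)C)C[C@H]2C(C)(C)O[C@@](CC=C(C)C)(C(Cl)=O)[C@@]12O[Si](CC)(CC)CC | intermediate
21 | methyl (1R,3aS,5S,7aS)-5-[(tert-butyldimethylsilyl)oxy]-1-[methoxy(methyl)carbamoyl]-3,3-dimethyl-1-(3-methylbut-2-en-1-yl)-7a-[(triethylsilyl)oxy]-1,3,3a,4,5,7a-hexahydro-2-benzofuran-7-carboxylate | COC(=O)C1=C[C@@H](O[Si](C)(C)C(C)(C)C)C[C@H]2C(C)(C)O[C@@](CC=C(C)C)(C(=O)N(C)OC)[C@@]12O[Si](CC)(CC)CC | intermediate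
22 | potassium dienolate of 21 | COC([O-])=C1C=C(O[Si](C)(C)C(C)(C)C)C[C@H]2C(C)(C)O[C@@](CC=C(C)C)(C(=O)N(C)OC)[C@@]12O[Si](CC)(CC)CC.[K+] | intermediate
23 | tetrahedral adduct (potassium alkoxide of the cage N-methoxy-N-methyl hemiaminal) | COC(=O)C1=C[C@]3(O[Si](C)(C)C(C)(C)C)C[C@H]4C(C)(C)O[C@@](CC=C(C)C)(C3([O-])N(C)OC)[C@@]14O[Si](CC)(CC)CC.[K+] | intermediate
24 | methyl (3R)-1-[(tert-butyldimethylsilyl)oxy]-5,5-dimethyl-3-(3-methylbut-2-en-1-yl)-2-oxo-7-[(triethylsilyl)oxy]-4-oxatricyclo[4.3.1.0^3,7]dec-8-ene-8-carboxylate | COC(=O)C1=C[C@]3(O[Si](C)(C)C(C)(C)C)C[C@H]4C(C)(C)O[C@@](CC=C(C)C)(C3=O)[C@@]14O[Si](CC)(CC)CC | intermediate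
25 | methyl (3R)-1,7-dihydroxy-5,5-dimethyl-3-(3-methylbut-2-en-1-yl)-2-oxo-4-oxatricyclo[4.3.1.0^3,7]dec-8-ene-8-carboxylate | COC(=O)C1=C[C@]3(O)C[C@H]4C(C)(C)O[C@@](CC=C(C)C)(C3=O)[C@@]14O | intermediate
26 | (3R)-1,7-dihydroxy-5,5-dimethyl-3-(3-methylbut-2-en-1-yl)-2-oxo-4-oxatricyclo[4.3.1.0^3,7]dec-8-ene-8-carboxylic acid | OC(=O)C1=C[C@]3(O)C[C@H]4C(C)(C)O[C@@](CC=C(C)C)(C3=O)[C@@]14O | intermediate
27 | 1,2,3,5-tetramethoxybenzene | COc1cc(OC)c(OC)c(OC)c1 | starting material
28 | 1,2,3,5-tetramethoxy-4-(3-methylbut-2-en-1-yl)benzene | COc1cc(OC)c(CC=C(C)C)c(OC)c1OC | intermediate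
29 | 2,6-dimethoxy-3-(3-methylbut-2-en-1-yl)cyclohexa-2,5-diene-1,4-dione | COC1=CC(=O)C(CC=C(C)C)=C(OC)C1=O | intermediate
30 | 2-hydroxy-6-methoxy-5-(3-methylbut-2-en-1-yl)cyclohexa-2,5-diene-1,4-dione | COC1=C(CC=C(C)C)C(=O)C=C(O)C1=O | intermediate
31 | 3-methylbut-2-enal | CC(C)=CC=O | starting material
32 | 7-methoxy-2,2-dimethyl-6-(3-methylbut-2-en-1-yl)-2H-chromene-5,8-dione | COC1=C(CC=C(C)C)C(=O)C2=C(OC(C)(C)C=C2)C1=O | intermediate
33 | 7-hydroxy-2,2-dimethyl-6-(3-methylbut-2-en-1-yl)-2H-chromene-5,8-dione | OC1=C(CC=C(C)C)C(=O)C2=C(OC(C)(C)C=C2)C1=O | intermediate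
34 | acyloxyquinone (7-O-acyl derivative of 33 with acid 26) | CC(C)=CCC1=C(OC(=O)C5=C[C@]3(O)C[C@H]4C(C)(C)O[C@@](CC=C(C)C)(C3=O)[C@@]54O)C(=O)C2=C(OC(C)(C)C=C2)C1=O | intermediate
35 | CNP0222516.1 | CC(C)=CC[C@H]1C(=O)C2=C(OC(C)(C)C=C2)C(=O)[C@@]12OC(=O)C1=C[C@]3(O)C[C@H]4C(C)(C)O[C@@](CC=C(C)C)(C3=O)[C@@]14O2 | target

## Step count and least certain steps

Total step count: 22. Longest linear sequence: 14 steps (steps 1–4, 8–16 and 22, from 1 to 35).

**Step 22 (proposed new method).**
- What may go wrong: after the alcohol has added, the intermediate can expel the carboxylate and open to a quinone ether acid instead of being protonated at carbon; the equilibration may also settle on another spiro epimer.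
- Fallback (known chemistry), from 26 back to 35: 26 is persilylated with Me3SiCl/Et3N to its tris(trimethylsilyl) derivative F1. F1 is condensed with 33 under catalytic TMSOTf in CH2Cl2 at −78 → −20 °C, the established silyl-triflate-catalysed formation of 1,3-dioxan-4-ones from silylated β-hydroxy acids and carbonyl compounds. Mild aqueous acid removes the bridgehead trimethylsilyl ether and returns the route at 35.

**Step 14 (key step).**
- What may go wrong: β-loss of the triethylsilyloxy group from the dienolate; no closure because the amide carbonyl is shielded by two neighbouring fully substituted carbons; base-induced fragmentation of the N-methoxy group.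
- Fallback, from 21 back to 24: the amide of 21 is reduced with Cp2Zr(H)Cl to aldehyde F2, a far better electrophile. F2 is closed by the same γ-deprotonation (KN(SiMe3)2, −78 °C) as an intramolecular vinylogous aldol addition to the cage carbinol F3. Dess–Martin oxidation of F3 returns the route at 24.

**Step 8.**
- What may go wrong: O-alkylation or no alkylation at the enolate carbon next to the gem-dimethyl group, and an unfavourable ratio of C-4 epimers.
- Fallback, from 5 back to 12: the order of the two alkylations is reversed. Triflate 11 is converted with NaI into iodide F4. The more reactive 2,4-dianion of 5 (LiN(iPr)2, 2 equiv) is alkylated at C-4 with F4 to give F5. Asymmetric phase-transfer prenylation of F5 with 6 then places the prenyl group trans to the existing chain, which is the relationship required, and returns the route at 12. Material from the mismatched C-4 epimer is recycled by base epimerisation.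

**Step 10.**
- What may go wrong: proton transfer from C-4 to the ester enolate (epimerisation, no ring), retro-aldol before silylation, or slow closure on the ester-bearing face of the ketone.
- Fallback, from 14 back to 18: [(Ph3P)CuH]6-mediated intramolecular reductive aldol cyclisation of 14 gives the saturated hydroxy ester F6. Its dianion (LiN(iPr)2, 2.2 equiv) is selenenylated with PhSeBr to F7. Oxidation with H2O2 and selenoxide syn-elimination, which can only run toward C-6, give the hydroxy enoate F8. Silylation with TESOTf returns the route at 18.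

## Further compounds

F1 | step 22 | tris(trimethylsilyl) derivative of 26 (silyl ester, 1- and 7-silyl ethers) | C[Si](C)(C)OC(=O)C1=C[C@]3(O[Si](C)(C)C)C[C@H]4C(C)(C)O[C@@](CC=C(C)C)(C3=O)[C@@]14O[Si](C)(C)C
F2 | step 14 | methyl (1R,3aS,5S,7aS)-5-[(tert-butyldimethylsilyl)oxy]-1-formyl-3,3-dimethyl-1-(3-methylbut-2-en-1-yl)-7a-[(triethylsilyl)oxy]-1,3,3a,4,5,7a-hexahydro-2-benzofuran-7-carboxylate | COC(=O)C1=C[C@@H](O[Si](C)(C)C(C)(C)C)C[C@H]2C(C)(C)O[C@@](CC=C(C)C)(C=O)[C@@]12O[Si](CC)(CC)CC
F3 | step 14 | methyl (3S)-1-[(tert-butyldimethylsilyl)oxy]-2-hydroxy-5,5-dimethyl-3-(3-methylbut-2-en-1-yl)-7-[(triethylsilyl)oxy]-4-oxatricyclo[4.3.1.0^3,7]dec-8-ene-8-carboxylate (carbinol epimers) | COC(=O)C1=C[C@]3(O[Si](C)(C)C(C)(C)C)C[C@H]4C(C)(C)O[C@@](CC=C(C)C)(C3O)[C@@]14O[Si](CC)(CC)CC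
F4 | step 8 | (2R)-2-[(tert-butyldimethylsilyl)oxy]-1-iodobut-3-ene | C=C[C@@H](O[Si](C)(C)C(C)(C)C)CI
F5 | step 8 | tert-butyl 4-{(2S)-2-[(tert-butyldimethylsilyl)oxy]but-3-en-1-yl}-5,5-dimethyl-3-oxooxolane-2-carboxylate (epimers at C-2/C-4) | CC(C)(C)OC(=O)C1OC(C)(C)C(C[C@H](O[Si](C)(C)C(C)(C)C)C=C)C1=O
F6 | step 10 | 1-tert-butyl 7-methyl (1R)-5-[(tert-butyldimethylsilyl)oxy]-7a-hydroxy-3,3-dimethyl-1-(3-methylbut-2-en-1-yl)octahydro-2-benzofuran-1,7-dicarboxylate (cis-fused) | COC(=O)C1C[C@@H](O[Si](C)(C)C(C)(C)C)C[C@H]2C(C)(C)O[C@@](CC=C(C)C)(C(=O)OC(C)(C)C)[C@@]12O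
F7 | step 10 | 7-(phenylselanyl) derivative of F6 | COC(=O)C1([Se]c3ccccc3)C[C@@H](O[Si](C)(C)C(C)(C)C)C[C@H]2C(C)(C)O[C@@](CC=C(C)C)(C(=O)OC(C)(C)C)[C@@]12O
F8 | step 10 | 1-tert-butyl 7-methyl (1R)-5-[(tert-butyldimethylsilyl)oxy]-7a-hydroxy-3,3-dimethyl-1-(3-methylbut-2-en-1-yl)-1,3,3a,4,5,7a-hexahydro-2-benzofuran-1,7-dicarboxylate | COC(=O)C1=C[C@@H](O[Si](C)(C)C(C)(C)C)C[C@H]2C(C)(C)O[C@@](CC=C(C)C)(C(=O)OC(C)(C)C)[C@@]12O
A1 | alternative 1 | methyl 3,5-dihydroxy-3-(3-methylbut-2-en-1-yl)-4,6-dioxo-5-(prop-2-en-1-yl)cyclohex-1-ene-1-carboxylate (Prins substrate) | COC(=O)C1=C[C@](O)(CC=C(C)C)C(=O)[C@@](O)(CC=C)C1=O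
A2 | alternative 1 | allyl cage β-hydroxy ester | COC(=O)C1=C[C@]3(O)C[C@H]4C(C)(C)O[C@@](CC=C)(C3=O)[C@@]14O
A3 | alternative 2 | tert-butyl (2R)-3-[(tert-butyldimethylsilyl)oxy]-5,5-dimethyl-2-(3-methylbut-2-en-1-yl)-2,5-dihydrofuran-2-carboxylate (silyl enol ether of 7) | CC1(C)O[C@@](CC=C(C)C)(C(=O)OC(C)(C)C)C(O[Si](C)(C)C(C)(C)C)=C1
A4 | alternative 2 | methyl 5-(pivaloyloxy)-2-oxo-2H-pyran-3-carboxylate | COC(=O)C1=CC(OC(=O)C(C)(C)C)=COC1=O
A5 | alternative 2 | oxolane-fused cyclohexadiene diester | COC(=O)C1=CC(OC(=O)C(C)(C)C)=C[C@H]2C(C)(C)O[C@@](CC=C(C)C)(C(=O)OC(C)(C)C)[C@@]12O[Si](C)(C)C(C)(C)C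
A6 | alternative 3 | oxolane-fused cyclohexanedione with a tertiary propargylic alcohol bearing a methyl ynoate (reductive aldol substrate) | COC(=O)C#C[C@]1(O)C[C@H]2C(C)(C)O[C@@](CC=C(C)C)(C1=O)C2=O
A7 | alternative 3 | cage β-hydroxy ester (identical with 25) | COC(=O)C1=C[C@]3(O)C[C@H]4C(C)(C)O[C@@](CC=C(C)C)(C3=O)[C@@]14O
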